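**Retrosynthetic overview**

- The target, 3-henicosyl-2-hydroxy-5-methoxy-1,4-benzoquinone, is traced back to 3-henicosyl-2,5-dimethoxy-1,4-benzoquinone (regioselective hydrolysis of the C2 methoxy group) and then to 3-henicosyl-1,2,4,5-tetramethoxybenzene (oxidative demethylation).
- Key disconnection: the side-chain bond C6′–C7′ (numbered from the ring). It is formed by a nickel-catalysed decarboxylative cross-electrophile coupling of a 6-arylhexyl bromide with the N-hydroxyphthalimide ester of palmitic acid, which unites two carbons of like (electrophilic) polarity through a radical.
- Enabling feature: C6′–C7′ joins two unactivated CH2 groups of the unbranched C21 chain. C7′–C21′ plus one carboxyl carbon is palmitic acid, and C1′–C6′ hold the reacting carbon five CH2 groups away from the six-membered carbocycle, which is carried as a reduction-inert 1,2,4,5-tetramethoxybenzene.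
- The bromide comes from lithiation of 1,2,4,5-tetramethoxybenzene at C3–H (flanked by two OMe groups) and alkylation with 1,6-dibromohexane.
- Ring order: the only ring is bought as the arene; no ring is formed, and it is raised to the quinone level only after the coupling.

Key step: step 3

Remark: the target has no stereocentre and is made as the 2-hydroxy-1,4-benzoquinone tautomer drawn in the SMILES.

**Route**

Step 1
Reactants: 1 1,2,4,5-tetramethoxybenzene; 2 1,6-dibromohexane
Product: 4 3-(6-bromohexyl)-1,2,4,5-tetramethoxybenzene, via 2,3,5,6-tetramethoxyphenyllithium 3 (not isolated)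
Conditions: n-BuLi (1.05 equiv), THF, 0 °C → rt; then added to 2 (4 equiv), THF, −78 °C → rt
Reagents that add atoms: none
Why: Directed ortho-lithiation removes the ring proton flanked by two methoxy groups, and SN2 alkylation of the aryllithium by the primary dibromide, used in excess and with inverse addition, should stop at mono-arylation of the C6 chain.

Step 2
Reactants: 5 palmitic acid (hexadecanoic acid); 6 N-hydroxyphthalimide
Product: 7 1,3-dioxoisoindolin-2-yl hexadecanoate
Conditions: DIC (1.1 equiv), DMAP (10 mol%), CH2Cl2, rt
Reagents that add atoms: none
Why: Carbodiimide (Steglich-type) esterification of an unhindered fatty acid with N-hydroxyphthalimide is the standard entry to a redox-active ester.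

Step 3
Reactants: 4 3-(6-bromohexyl)-1,2,4,5-tetramethoxybenzene; 7 1,3-dioxoisoindolin-2-yl hexadecanoate
Product: 8 3-henicosyl-1,2,4,5-tetramethoxybenzene
Conditions: 7 (2.0 equiv), NiBr2·glyme (10 mol%), 4,4′-di-tert-butyl-2,2′-bipyridine-type ligand (10 mol%), Zn dust (3 equiv), DMA/THF, 25 °C
Reagents that add atoms: none
Why: Zinc turns over a low-valent nickel–bipyridine catalyst that activates the primary C–Br bond of 4 (halogen abstraction/oxidative addition) and, by single-electron transfer, fragments the phthalimide ester 7 to CO2, phthalimide anion and the pentadecyl radical; capture of this radical by the 6-arylhexyl–nickel species gives a dialkyl–Ni(III) that reductively eliminates the new CH2–CH2 bond. The closest known reaction type is the nickel-catalysed decarboxylative C(sp3)–C(sp3) cross-electrophile coupling of N-hydroxyphthalimide esters with unactivated primary alkyl bromides under zinc reduction. No ring is closed and no stereocentre is formed. The selectivity needed is cross- over homo-coupling of two primary electrophiles; it is secured by the different activation modes of the two partners (C–Br versus redox-active ester), by the excess of the cheap fatty-acid ester 7, and by the easy chromatographic removal of the hydrocarbon by-products from the polar tetramethoxyarene. The tetramethoxybenzene ring carries no reducible group, and the five CH2 groups between it and the reacting carbon exclude benzylic stabilisation and fast radical cyclisation onto the ring.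

Step 4
Reactants: 8 3-henicosyl-1,2,4,5-tetramethoxybenzene
Product: 9 3-henicosyl-2,5-dimethoxy-1,4-benzoquinone
Conditions: CAN (2.5 equiv), MeCN/CH2Cl2/H2O, 0 °C → rt
Reagents that add atoms: water, O
Why: Cerium(IV) oxidative demethylation of a para-dimethoxyarene (arene radical cation, ipso attack of water, loss of methanol) should give the para-quinone, and both para pairs of methoxy groups lead to the same product.

Step 5
Reactants: 9 3-henicosyl-2,5-dimethoxy-1,4-benzoquinone
Product: 10 3-henicosyl-2-hydroxy-5-methoxy-1,4-benzoquinone
Conditions: 70% aq. HClO4, 1,4-dioxane, rt, stopped at mono-hydrolysis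
Reagents that add atoms: water, O
Why: Acid-catalysed addition–elimination hydrolysis of a vinylogous ester should take place at the C2 methoxy group, which is flanked by the alkyl chain and twisted out of conjugation, as is usual for 3-alkyl-2,5-dimethoxybenzoquinones, and the resulting vinylogous acid is deactivated towards a second hydrolysis.

**Compound list**

1 | 1,2,4,5-tetramethoxybenzene | COc1cc(OC)c(OC)cc1OC | starting material
2 | 1,6-dibromohexane | BrCCCCCCBr | starting material
3 | 2,3,5,6-tetramethoxyphenyllithium | [Li]c1c(OC)c(OC)cc(OC)c1OC | intermediate
4 | 3-(6-bromohexyl)-1,2,4,5-tetramethoxybenzene | COc1cc(OC)c(OC)c(CCCCCCBr)c1OC | intermediate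
5 | palmitic acid (hexadecanoic acid) | CCCCCCCCCCCCCCCC(=O)O | starting material
6 | N-hydroxyphthalimide | O=C1c2ccccc2C(=O)N1O | starting material
7 | 1,3-dioxoisoindolin-2-yl hexadecanoate | CCCCCCCCCCCCCCCC(=O)ON1C(=O)c2ccccc2C1=O | intermediate
8 | 3-henicosyl-1,2,4,5-tetramethoxybenzene | CCCCCCCCCCCCCCCCCCCCCc1c(OC)c(OC)cc(OC)c1OC | intermediate
9 | 3-henicosyl-2,5-dimethoxy-1,4-benzoquinone | CCCCCCCCCCCCCCCCCCCCCC1=C(OC)C(=O)C=C(OC)C1=O | intermediate
10 | 3-henicosyl-2-hydroxy-5-methoxy-1,4-benzoquinone | CCCCCCCCCCCCCCCCCCCCCC1=C(O)C(=O)C=C(OC)C1=O | target

**Step count and risks**

Total step count: 5. Longest linear sequence: 4 steps (steps 1, 3, 4, 5).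

Steps most likely to fail:

1. Step 3. Homo-coupling of either electrophile, hydrodehalogenation of the bromide or β-hydride elimination at nickel may outrun the cross-coupling. The fallback sets out from 4 and abandons the like-polarity union for a polar one. Commercial 1-bromopentadecane (CCCCCCCCCCCCCCCBr) is converted with magnesium in THF into pentadecylmagnesium bromide F1. F1 is then coupled with 4 under copper catalysis (Li2CuCl4, THF, −10 °C → rt), a Grignard–alkyl bromide coupling that the tetramethoxyarene should tolerate. The route is rejoined at 8.

2. Step 5. Hydrolysis may run on to the dihydroxyquinone, or discrimination between the two vinylogous-ester methoxy groups may be poor. The fallback sets out from 9 and replaces selective removal by full removal and selective re-installation. Exhaustive hydrolysis (aq. NaOH, EtOH/THF, then acidification) should give 3-henicosyl-2,5-dihydroxy-1,4-benzoquinone F2. Acid-catalysed vinylogous Fischer esterification of F2 (MeOH, cat. H2SO4, reflux, followed closely) should then methylate the unhindered C5 hydroxyl next to C6–H in preference to the C2 hydroxyl buttressed by the chain. The route is rejoined at 10.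

3. Step 4. Competing oxidation to the ortho-quinone, over-oxidation, or incomplete conversion of the waxy arene in the aqueous medium may erode the step. The fallback sets out from 8 and uses anodic instead of chemical oxidation. Electrolysis at a platinum anode (1% KOH in MeOH/THF, 0 °C, undivided cell, constant current) should give the quinone bis(dimethyl ketal) 1-henicosyl-2,3,3,5,6,6-hexamethoxycyclohexa-1,4-diene F3; its regioisomer from the other para pair would converge on the same quinone. Mild hydrolysis of both ketal carbons (dilute aq. HCl, acetone, rt) rejoins the route at 9.

**Further compounds**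

F1 | step 3 | pentadecylmagnesium bromide | CCCCCCCCCCCCCCC[Mg]Br
F2 | step 5 | 3-henicosyl-2,5-dihydroxy-1,4-benzoquinone | CCCCCCCCCCCCCCCCCCCCCC1=C(O)C(=O)C=C(O)C1=O
F3 | step 4 | 1-henicosyl-2,3,3,5,6,6-hexamethoxycyclohexa-1,4-diene | CCCCCCCCCCCCCCCCCCCCCC1=C(OC)C(OC)(OC)C=C(OC)C1(OC)OC
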